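## Retrosynthetic overview
1. The esters go on last. The 9-ester is added to the 7,9-diol with transient 7-O-silylation, and the 9α-OH comes from a 7-OH-directed reduction of a 9-ketone.
2. The 8α-angelate and 7β-OH pair comes from SN2 opening of a 7β,8β-epoxy-9-ketone by angelate.
3. Key bond C10–C11 (closes the cyclobutane, creates quaternary C10): oxidative coupling of the bis-enolate of a cis-fused 6–7 1,6-diketone. This joins two α-carbons that are both normally donors.
4. The seven-membered ring comes from CHMe insertion (diazoethane) into an epoxy-decalone. The enone ring comes from a Diels–Alder reaction of an acetylacetone-derived diene, anti to the oxirane of an enantiopure epoxy-enone.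
5. Ring order: six (bought), six (Diels–Alder), seven (expansion), four (coupling). All stereocentres relay from one catalytic asymmetric epoxidation.

Numbering of late compounds follows the longipinane skeleton: C1 ketone, C2=C3(Me), C4, C5, C6(Me2), C7, C8, C9, C10(Me), C11. The cyclobutane is C4–C5–C11–C10.

Assumption: the quinine-derived amine salt in step 1 gives the (1S,6S)-epoxide. If the sense proves opposite, the quinidine-derived pseudo-enantiomer is used.

## Route

**Step 1**
Reactants: 1 4,4-dimethylcyclohex-2-en-1-one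
Product: 2 (1S,6S)-5,5-dimethyl-7-oxabicyclo[4.1.0]heptan-2-one
Conditions: 9-amino-9-deoxy-epi-quinine (C20H25N3O, 10 mol%), CF3CO2H (20 mol%), 50% aq H2O2 (1.5 equiv), dioxane, 35 °C
Reagents that add atoms: hydrogen peroxide, OO
Why: Iminium-catalysed asymmetric Weitz–Scheffer epoxidation, in which the chiral primary-amine salt steers conjugate addition of H2O2 and ring closure to one enantioface and so sets the future C7 and C8 (cis by ring constraint).

**Step 2**
Reactants: 2 (1S,6S)-5,5-dimethyl-7-oxabicyclo[4.1.0]heptan-2-one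
Product: 4 (1S,6S)-5,5-dimethyl-7-oxabicyclo[4.1.0]hept-3-en-2-one, via lithium enolate 3 (not isolated)
Conditions: LDA (1.1 equiv), THF, −78 °C; then PhS(Cl)=N-t-Bu (1.2 equiv), −78 °C
Reagents that add atoms: none
Why: Mukaiyama one-pot dehydrogenation, in which only the CH2 flank can enolise and S-attack followed by syn-elimination of the sulfenamide at −78 °C gives the enone without touching the oxirane stereocentres.

**Step 3**
Reactants: 5 (E)-4-methoxypent-3-en-2-one
Product: 6 (E)-2-(tert-butyldimethylsilyloxy)-4-methoxypenta-1,3-diene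
Conditions: TBSOTf (1.1 equiv), Et3N (1.5 equiv), Et2O, 0 °C
Reagents that add atoms: tert-butyldimethylsilyl triflate, CC(C)(C)[Si](C)(C)OS(=O)(=O)C(F)(F)F
Why: Soft enolisation and O-silylation of the acetyl CH3 of a vinylogous ester gives a methyl-substituted Danishefsky-type diene, and no stereocentre is formed.

**Step 4**
Reactants: 4 (1S,6S)-5,5-dimethyl-7-oxabicyclo[4.1.0]hept-3-en-2-one; 6 (E)-2-(tert-butyldimethylsilyloxy)-4-methoxypenta-1,3-diene
Product: 7 (2S,3S,4aR,8S,8aR)-6-(tert-butyldimethylsilyloxy)-2,3-epoxy-8-methoxy-4,4,8-trimethyl-3,4,4a,5,8,8a-hexahydronaphthalen-1(2H)-one (cis-fused; 4a-H, 8a-H and the oxirane O on one face; the C8 OMe epimer is inconsequential)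
Conditions: HN(SO2CF3)2 (5 mol%), CH2Cl2, −78 → −40 °C; Et3N quench
Reagents that add atoms: diene 6, CO/C(C)=C/C(=C)O[Si](C)(C)C(C)(C)C
Why: Silyl-triflimide-catalysed Diels–Alder (double Mukaiyama–Michael) reaction of a hindered enone, in which the nucleophilic CH2 terminus bonds to the β-carbon next to CMe2 and the diene adds anti to the oxirane, setting the cis ring fusion (future C4, C5) relative to C7 and C8.

**Step 5**
Reactants: 8 N-ethyl-N-nitrosourea
Product: 9 diazoethane (dry ethereal solution)
Conditions: 40% aq KOH, Et2O, 0 °C; ether layer decanted and dried over KOH pellets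
Reagents that add atoms: none
Why: Base-induced fragmentation of an N-nitrosourea is the standard preparation of a non-stabilised diazoalkane, and no stereocentre is formed.

**Step 6**
Reactants: 7 Diels–Alder adduct; 9 diazoethane
Product: 11 (4S,5R,7S,8S)-7,8-epoxy-10,11-secolongipin-2-ene-1,9-dione (cis-fused bicyclo[5.4.0]undecene; C10 epimers, erased in step 7), via ring-expanded silyl enol ether 10 (not isolated)
Conditions: Sc(OTf)3 (10 mol%), 9 (1.5 equiv), toluene–Et2O, −78 → −40 °C; then 1 M aq HCl, THF, 0 °C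
Reagents that add atoms: diazoethane 9, CC=[N+]=[N-]
Why: Büchner–Curtius–Schlotterbeck homologation, in which the electron-rich ring-fusion carbon C4 migrates with retention rather than the electron-poor oxirane carbon, placing CHMe (C10) between C4 and C9 before acid hydrolyses the enol ether and expels MeOH (E1cB) to give the 3-methyl enone.

**Step 7 (key step)**
Reactants: 11 (4S,5R,7S,8S)-7,8-epoxy-10,11-secolongipin-2-ene-1,9-dione
Product: 13 (4R,5S,7S,8S,10R,11R)-7,8-epoxylongipin-2-ene-1,9-dione, via dilithium bis-enolate 12 (not isolated)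
Conditions: 11 added to LDA (2.5 equiv), THF, −78 °C; then Fe(acac)3 (2.3 equiv), THF, −78 → 0 °C
Reagents that add atoms: none
Why: Proposed new method: each ketone has a single kinetic site (C11 as the α′-position of the enone, and C10 because the other flank of C9 is an oxirane C–H), the cis fusion holds C10 and C11 gauche at about 3 Å, one-electron oxidation by trivalent iron turns one enolate into an electrophilic α-keto radical (enolonium equivalent) that the neighbouring enolate captures, a second oxidation of the ketyl makes the 4-ring closure irreversible, the seven-ring tether allows only one configuration at C10 and C11, and the closest known reactions are intramolecular oxidative couplings of ketone, ester and amide bis-enolates by FeCl3, Fe(acac)3 or CuCl2, some of which close three- and four-membered rings.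

**Step 8**
Reactants: 13 (4R,5S,7S,8S,10R,11R)-7,8-epoxylongipin-2-ene-1,9-dione; 14 angelic acid ((Z)-2-methylbut-2-enoic acid)
Product: 15 (4R,5S,7S,8R,10R,11R)-8-angeloyloxy-7-hydroxylongipin-2-ene-1,9-dione
Conditions: 14 (3 equiv), Cs2CO3 (0.5 equiv), DMF, 40 °C
Reagents that add atoms: angelic acid 14, C/C=C(/C)C(=O)O
Why: SN2 opening of an α,β-epoxy ketone at the carbonyl-activated α-carbon (known for azide, thiolate, halide and acetate) occurs at C8 rather than neopentyl C7 with inversion, giving 8α-OAng and 7β-OH, while the acid buffer suppresses retro-aldol, dehydration and Z→E isomerisation.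

**Step 9**
Reactants: 15 (4R,5S,7S,8R,10R,11R)-8-angeloyloxy-7-hydroxylongipin-2-ene-1,9-dione
Product: 16 (4R,5S,7S,8R,9S,10R,11R)-8-angeloyloxy-7,9-dihydroxylongipin-2-en-1-one
Conditions: Me4NBH(OAc)3 (4 equiv), MeCN–AcOH (1:1), −30 °C
Reagents that add atoms: none
Why: Saksena–Evans hydroxyl-directed reduction, in which boron binds the 7β-OH and delivers hydride intramolecularly to the β-face of C9 to give the 1,3-anti 9α-alcohol (cis to 8-OAng), while the enone and the ester are inert to triacetoxyborohydride.

**Step 10**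
Reactants: 16 (4R,5S,7S,8R,9S,10R,11R)-8-angeloyloxy-7,9-dihydroxylongipin-2-en-1-one; 17 (R)-2-methylbutanoic acid
Product: 20 (4R,5S,7S,8R,9S,10R,11R)-8-angeloyloxy-7-hydroxy-9-[(2R)-2-methylbutanoyloxy]longipin-2-en-1-one, via 7-O-triethylsilyl ether 18 (not isolated), via silylated diester 19 (not isolated)
Conditions: Et3SiCl (1.05 equiv), Et3N, DMAP (cat.), CH2Cl2, −20 °C; then 17 (3 equiv), DCC (3 equiv), DMAP (1.5 equiv), 30 °C; then 1 M aq HCl, THF, 0 °C
Reagents that add atoms: (R)-2-methylbutanoic acid 17, OC(=O)[C@H](C)CC; chlorotriethylsilane, CC[Si](Cl)(CC)CC (silicon present only in 18 and 19)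
Why: Transient protection followed by Steglich esterification, in which the exposed equatorial 7-OH is silylated ahead of the axial 9-OH tucked under the cyclobutane, the remaining 9-OH is acylated without touching the acid's stereocentre, and dilute acid removes the silyl group.

## Compound list
1 | 4,4-dimethylcyclohex-2-en-1-one | CC1(C)CCC(=O)C=C1 | starting material
2 | (1S,6S)-5,5-dimethyl-7-oxabicyclo[4.1.0]heptan-2-one | O=C1CCC(C)(C)[C@@H]2O[C@H]12 | intermediate
3 | lithium enolate of 2 | [Li+].[O-]C1=CCC(C)(C)[C@@H]2O[C@H]12 | intermediate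
4 | (1S,6S)-5,5-dimethyl-7-oxabicyclo[4.1.0]hept-3-en-2-one | O=C1C=CC(C)(C)[C@@H]2O[C@H]12 | intermediate
5 | (E)-4-methoxypent-3-en-2-one | CO/C(C)=C/C(C)=O | starting material
6 | (E)-2-(tert-butyldimethylsilyloxy)-4-methoxypenta-1,3-diene | CO/C(C)=C/C(=C)O[Si](C)(C)C(C)(C)C | intermediate
7 | cis-fused, oxirane-anti Diels–Alder adduct (2S,3S,4aR,8S,8aR) | CC(C)(C)[Si](C)(C)OC1=C[C@](C)(OC)[C@@H]2C(=O)[C@H]3O[C@H]3C(C)(C)[C@@H]2C1 | intermediate
8 | N-ethyl-N-nitrosourea | CCN(N=O)C(N)=O | starting material
9 | diazoethane | CC=[N+]=[N-] | intermediate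
10 | ring-expanded silyl enol ether (C10 epimers) | CC(C)(C)[Si](C)(C)OC1=C[C@](C)(OC)[C@@H]2C(C)C(=O)[C@H]3O[C@H]3C(C)(C)[C@@H]2C1 | intermediate
11 | (4S,5R,7S,8S)-7,8-epoxy-10,11-secolongipin-2-ene-1,9-dione (C10 epimers) | O=C1C=C(C)[C@@H]2C(C)C(=O)[C@H]3O[C@H]3C(C)(C)[C@@H]2C1 | intermediate
12 | dilithium 1,9-bis-enolate of 11 | [Li+].[Li+].[O-]C1=C[C@H]2C(C)(C)[C@@H]3O[C@@H]3C([O-])=C(C)[C@H]2C(C)=C1 | intermediate
13 | (4R,5S,7S,8S,10R,11R)-7,8-epoxylongipin-2-ene-1,9-dione | O=C1[C@H]2O[C@H]2C(C)(C)[C@@H]3[C@H]4C(=O)C=C(C)[C@@H]3[C@@]14C | intermediate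
14 | angelic acid | C/C=C(/C)C(=O)O | starting material
15 | (4R,5S,7S,8R,10R,11R)-8-angeloyloxy-7-hydroxylongipin-2-ene-1,9-dione | C/C=C(/C)C(=O)O[C@@H]1[C@@H](O)C(C)(C)[C@@H]2[C@H]3C(=O)C=C(C)[C@@H]2[C@@]3(C)C1=O | intermediate
16 | (4R,5S,7S,8R,9S,10R,11R)-8-angeloyloxy-7,9-dihydroxylongipin-2-en-1-one | C/C=C(/C)C(=O)O[C@@H]1[C@@H](O)C(C)(C)[C@@H]2[C@H]3C(=O)C=C(C)[C@@H]2[C@@]3(C)[C@@H]1O | intermediate
17 | (R)-2-methylbutanoic acid | OC(=O)[C@H](C)CC | starting material
18 | 7-O-triethylsilyl ether of 16 | C/C=C(/C)C(=O)O[C@@H]1[C@@H](O[Si](CC)(CC)CC)C(C)(C)[C@@H]2[C@H]3C(=O)C=C(C)[C@@H]2[C@@]3(C)[C@@H]1O | intermediate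
19 | 7-O-triethylsilyl ether of 20 | C/C=C(/C)C(=O)O[C@@H]1[C@@H](O[Si](CC)(CC)CC)C(C)(C)[C@@H]2[C@H]3C(=O)C=C(C)[C@@H]2[C@@]3(C)[C@@H]1OC(=O)[C@H](C)CC | intermediate
20 | CNP0202800.1, (4R,5S,7S,8R,9S,10R,11R)-8-angeloyloxy-7-hydroxy-9-[(2R)-2-methylbutanoyloxy]longipin-2-en-1-one | C/C=C(/C)C(=O)O[C@@H]1[C@@H](O)C(C)(C)[C@@H]2[C@H]3C(=O)C=C(C)[C@@H]2[C@@]3(C)[C@@H]1OC(=O)[C@H](C)CC | target

## Step count
- Total steps: 10.
- Longest linear sequence: 8 (1 → 2 → 4 → 7 → 11 → 13 → 15 → 16 → 20).

## Steps most likely to fail, with fallbacks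

**Step 7 (oxidative cyclobutane closure).** A mono-enolate can undergo transannular aldol addition, and over-oxidation could aromatise the enone ring. The fallback sets out from 11 and replaces electron-transfer coupling with a two-electron sequence. An in-situ LDA/Me3SiCl quench traps only the faster-formed C11 enolate as the trimethylsilyl dienol ether F2. N-Iodosuccinimide converts this into the 11-iodo enone F3, an isolated enolonium equivalent. KHMDS then removes the C10 proton, and the tetrasubstituted enolate displaces iodide in a 4-exo-tet SN2 closure. This comes back to the route at 13.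

**Step 6 (diazoethane insertion).** Spiro-epoxide formation, Lewis-acid damage to the oxirane or enol ether, and diazoalkane decomposition all compete with insertion. The fallback sets out from 7 and uses a semipinacol route. 1-(Phenylselanyl)ethyllithium, made from 1,1-bis(phenylselanyl)ethane and n-BuLi at −78 °C, adds to the ketone to give the β-hydroxy selenide F1. AgBF4 on alumina activates selenium as a leaving group, so C4 migrates to the carbinyl side chain. This comes back at 10, which the same acid treatment converts into 11.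

**Step 8 (angelate opening).** The carboxylate is a weak nucleophile, and the product can dehydrate, undergo retro-aldol cleavage or suffer acyl migration. The fallback sets out from 13. Reductive opening with PhSeSePh/NaBH4 in EtOH–AcOH gives the 7β-hydroxy dione F4. Double deprotonation with LiHMDS and oxidation with 2-(phenylsulfonyl)-3-phenyloxaziridine, approaching anti to the 7-alkoxide, gives the 7β,8α-diol F5. Yamaguchi esterification with angelic acid then acylates the unhindered 8-OH in preference to the neopentyl 7-OH. This comes back at 15.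

## Further compounds
F1 | step 6 | β-hydroxy selenide from 7 (carbinol and Se-bearing centres undefined) | CC(C)(C)[Si](C)(C)OC1=C[C@](C)(OC)[C@@H]2C(O)(C(C)[Se]c3ccccc3)[C@H]4O[C@H]4C(C)(C)[C@@H]2C1
F2 | step 7 | 1-trimethylsilyloxy-1(11),2-diene of 11 | C[Si](C)(C)OC1=C[C@H]2C(C)(C)[C@@H]3O[C@@H]3C(=O)C(C)[C@H]2C(C)=C1
F3 | step 7 | 11-iodo derivative of 11 | O=C1C=C(C)[C@@H]2C(C)C(=O)[C@H]3O[C@H]3C(C)(C)[C@@H]2C1I
F4 | step 8 | (4R,5S,7R,10R,11R)-7-hydroxylongipin-2-ene-1,9-dione | O=C1C[C@@H](O)C(C)(C)[C@@H]2[C@H]3C(=O)C=C(C)[C@@H]2[C@@]13C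
F5 | step 8 | 7β,8α-dihydroxylongipin-2-ene-1,9-dione | O=C1[C@H](O)[C@@H](O)C(C)(C)[C@@H]2[C@H]3C(=O)C=C(C)[C@@H]2[C@@]13C
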